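Read the starting material column before the target column, and count how many half-lives of starting material the flask has had.

in all of them: starting material 21 mM; partner 37.8 mM

|  | temperature | remark | time |
|---|---|---|---|
| delta | −20 °C | the very flask that is asked about, followed so far |  |
| epsilon | −14 °C | run made earlier |  |
| flask | −20 °C |  | 6.0 d |

| run | time / h | target / % | starting material / % |
|---|---|---|---|
| delta | 25.0 | 19.3 | 18.6 |
| delta | 50.0 | 28.2 | 2.9 |
| delta | 72.0 | 30.8 | 0.1 |
| delta | 96.0 | 28.7 | 0.1 |
| delta | 120 | 28.1 | 0 |
| epsilon | 25.0 | 31.5 | 3.2 |
| epsilon | 50.0 | 33.8 | 0.5 |
| epsilon | 72.0 | 36.2 | 1.4 |
| epsilon | 96.0 | 35.0 | 0 |
| epsilon | 120 | 35.4 | 1.1 |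

(scatter of a reading: 1 percentage point)

- Sunday's: at 6.0 d take out 90% of the target then present, then wait 6.0 d
- Monday's: at 6.0 d add partner, 100% of the amount charged, then wait 6.0 d
- Thursday's: at 6.0 d raise the temperature by 25 K, then wait 6.0 d
- Wednesday's: change nothing and wait 6.0 d more

- percent here means starting material units held: one side product counts as two
- what is said of by-product includes crystals
- crystals is a solid; its amount is given per volume of the solution
- what is taken out of target is counted as made
- steps that have been proposed: target <-> isomer of the product; intermediate -> target; starting material + target -> side product; starting material + partner -> intermediate + by-product; crystals <-> by-product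
- additions bring no volume worth counting

- target, in percent of the starting material first charged, at 6.0 d
- what to do for the largest gain in target; "none" if nothing gains more than 2 percentage points (Sunday's / Monday's / Thursday's / Wednesday's / none)
- target present, with what was taken out counted in, in percent of the starting material first charged, after Sunday's
- target present, with what was taken out counted in, in percent of the starting material first charged, after Monday's

The delta run is this flask so far. The charge holds more partner than starting material, with

[partner]/[starting material] = 1.80

That makes starting material the limiting reagent, but it is no flood of partner, so what follows is a half-life read from the decay and not a pseudo-first-order constant. Its first delta reading gives a half-life of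

10.3 h

and the next interval gives 9.32 h, so one half-life will do for counting on these readings. The stop number, time in the flask divided by that half-life, is

14.0

Because the half-life is far shorter than 6.0 d, I expect the flask to have stopped before the look, and I take "now" from the flat delta readings after 72.0 h: their mean is 29.2%. Wednesday's should then give nothing, and Monday's partner meets a reading of 0% starting material.

The epsilon run reads a half-life of 5.03 h, shorter by a factor 2.05, and a plateau of 35.5%, higher than in the delta run. So I look for a gain in moving the plateau, not in waiting. The stop number does not size that gain.

The forecast gives 29%, Thursday's, 41% and 29%, on the ground that “removing target lets isomer refill it”.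

The flask gives 29.4%. The best option is Thursday's, gaining 19 percentage points, with 40.4% after Sunday's and 29.3% after Monday's.

    target ⇌ isomer of the product (K = 0.723, k = 4.37 × 10⁻⁴ /min, Ea = 90.0 kJ/mol, ΔH = −65.0 kJ/mol)
    intermediate → target (k = 0.00105 /min, Ea = 85.0 kJ/mol)
    starting material + target → side product (k = 0.129 /M/min, Ea = 41.0 kJ/mol)
    starting material + partner → intermediate + by-product (k = 0.0286 /M/min, Ea = 51.0 kJ/mol)
    crystals ⇌ by-product, rate k5*(cs5 - [by-product]) while solid is left; crystals form when [by-product] > cs5 (solubility = 6.90 mM, k = 0.0338 /min)
    (constants at −20 °C)

With its stop number of 14.0, the flask holds 0% starting material at 144 h, and its target stands at 29.3% at 1440 h. Now take the repeat at −35 °C. The half-life of starting material by the partner step alone, at the charged amounts, is 11 h in the flask; its barrier stretches that to 49.2 h in the repeat, which gives a stop number of 2.93 and 13.1% of the starting material left. That flask has not stopped: at 144 h it holds 15.2% starting material, 45.3% intermediate and 13.2% target.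

The readings were generated by integration for an exercise, noise included.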